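Ring A is the fully substituted ring, numbered as in a chalcone: C1' (cinnamoyl), C2' (OH), C3' (OMe), C4' (OH), C5' (O-acyl), C6' (OMe). Ring B is the phenyl ring.

## The problem

Target 16 has no fused rings and only one short chain. Its difficulty lies in ring A, a benzene with no C–H, which carries the cinnamoyl group at C1' and five oxygens in three states: free OH at C2' and C4', OMe at C3' and C6', and the (S)-2-methylbutanoate at C5'. A synthesis must decide which oxygen receives which group. The critical oxygen, O5', stands beside the free O4'–H, so a 1,2-acyl shift is always open, and para to O2'–H, so the ring is a hydroquinone monoester that oxidises readily to a quinone. The single stereocentre, C2 of the acyl chain, is remote from everything else: nothing in the molecule can set or repair it and it controls nothing, so it is best bought with (S)-2-methylbutanoic acid 11 and then only preserved. As the α-carbon of an activated aryl ester it is lost by enolisation or ketene formation once base is present. The aryl ester does not survive the hydroxide of a Claisen–Schmidt condensation, and the 2'-hydroxy-6'-methoxychalcone unit closes to a flavanone in acid or base, so the ester must arrive late and under nearly neutral conditions. The feature that opens the plan is the position of C5': it lies para to O2', ortho to O4' and ortho to the 6'-OMe group, so in the des-acyloxy chalcone 10 it is the only C–H of ring A and its most nucleophilic carbon. If the C1' substituent is removed as well, the remaining 2,5-dimethoxyresorcinol core (as in 5) has a mirror plane through C3' and C6' that makes C1' and C5' equivalent, so ring A is a symmetric arene whose two equal C–H bonds are spent once on carbon and once on oxygen.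

## Retrosynthesis

**Cut 1, C5'–O5' (16 ⇒ 10 + 14).**
- The aryl–oxygen bond is cut, not the acyl–oxygen bond. The acyl–oxygen cut leads to a triol in which three phenols must be told apart. The aryl–oxygen cut leads to chalcone 10, in which the site is the only ring C–H and no choice among oxygens arises.
- The bond joins two centres of like polarity, an electron-rich arene carbon and a carboxylate oxygen, so one partner must be reversed.
- Reversing the ring (oxidation to a cation by trivalent iodine or at an anode) places the charge on C1', C3' and C5'. It is best stabilised at C3' by that carbon's own OMe group, where capture by carboxylate is the normal outcome for 2-methoxyphenols.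
- The oxygen is therefore reversed instead, as the diacyl peroxide 14, and the ring keeps its natural polarity.
- Compound 10 is achiral, has one oxygen fewer and carries no ester.
- The forward reaction must be mono-selective, free of base and cold.

**Cut 2, O–O of 14 (14 ⇒ 11).** The peroxide is two molecules of the purchased acid 11 joined through H2O2. Carbodiimide activation avoids an acid chloride and any base, so the S centre is not put at risk. The half of 14 that is not transferred returns as 11.

**Cut 3, C1'–C(=O) (10 ⇒ 9 ⇒ 5 + 6).**
- The aryl–carbonyl bond is cut rather than the Cα=Cβ bond of the usual aldol plan.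
- In 5 the two ring C–H bonds are equivalent, and each lies between an OMOM and an OMe group, so only one aryllithium (7) can form.
- The Weinreb amide 6 delivers all nine carbons and the E alkene in one operation.
- Carbon goes on before oxygen because the ester would survive neither the organolithium nor the acid that removes the MOM groups.
- The forward step needs 1,2-addition without over-addition, which the chelated adduct 8 provides.

**Cut 4, C6'–O (5 ⇒ 4 ⇒ 2 ⇒ 1).**
- The oxygen para to the 3'-OMe group is removed, which leads to commercial 2-methoxyresorcinol 1.
- In the bis-MOM ether 2 this position is meta to both OMOM groups, so electrophilic substitution would avoid it.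
- It is, however, the only C–H without an ortho neighbour, which is what sterically governed iridium borylation selects (via 3).
- Oxidation to 4 and methylation restore the mirror plane in 5.

## Roads not taken

**Alternative 1:** (the most obvious)
- The cut: the acyl–O5' bond and the Cα=Cβ bond.
- Forward: Elbs persulfate oxidation at the acetophenone stage gives 1-(2,4,5-trihydroxy-3,6-dimethoxyphenyl)ethanone A1. Masking of O4', Claisen–Schmidt condensation with benzaldehyde to chalcone A2, carbodiimide esterification of O5' with 11 and acidic unmasking follow.
- Why the chosen plan is better: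
  - The same tetraoxygenated ring has to be made first in any case, after which four or five operations do what step 7 does in one.
  - Selectivity rests on reactivity differences among three phenols.
  - The aldol step exposes an air-sensitive hydroquinone to strong base.
  - The last step frees O4'–H next to the ester under the acid that also catalyses acyl shift and flavanone closure.

**Alternative 2:**
- The cut: C5'–O5', traced back to a C5'–C bond.
- Forward: Baeyer–Villiger insertion with aryl migration into the diketone A3.
- The appeal: the symmetric core is C-acylated twice and the S centre sits in the non-migrating group.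
- Why the chosen plan is better:
  - Ring A of A3 bears two aryl ketones, both chelated to an ortho OH, and the same electron-rich aryl group would migrate from either, so the structure offers no basis for choosing between them.
  - The peracid would also attack the ring and the enone.
  - Making A3 needs a Lewis-acid acylation with an α-chiral acyl chloride, and A3 itself is an enolisable sec-alkyl ketone, so the stereocentre is at risk twice.

**Alternative 3:**
- The cut: ring bonds C4'–C5' and C2'–C3', so that ring A is built from a cyclobutenone.
- Forward: a 1,2-dialkoxyvinyllithium adds to a 3-methoxy-4-acylcyclobutenedione, and the alkoxide is trapped with the acyl chloride of 11 to give A4. Thermal four-electron ring opening and six-electron closure then give phenol A5.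
- The appeal: the ketene oxygen becomes O2'–H and the carbinol oxygen keeps its acyl group as O5', so the para pair is differentiated by construction.
- Why the chosen plan is better:
  - A4 needs an unsymmetrical vinyl anion with two different alkoxy groups.
  - It also needs a cyclobutenedione bearing a cinnamoyl group, for which squarate chemistry offers only acyl-anion equivalents and later unmasking.
  - A tertiary allylic ester must survive heating above 100 °C.
  - The run-up alone would be longer than the whole chosen route.

Key step: step 7

Assumption: 1, 6 and 11 are taken as catalogue compounds (6 is otherwise one step from cinnamoyl chloride and MeNHOMe·HCl).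

## Route

Step 1
Reactants: 1 2-methoxyresorcinol
Product: 2 2-methoxy-1,3-bis(methoxymethoxy)benzene
Conditions: MOMCl, iPr2NEt, CH2Cl2, 0 °C to rt
Reagents that add atoms: chloromethyl methyl ether, COCCl
Why: O-alkylation of both phenols to formaldehyde acetals. The MOM groups survive base, the iridium catalyst and organolithiums, direct the later metalation and leave under mild acid.

Step 2
Reactants: 2 2-methoxy-1,3-bis(methoxymethoxy)benzene
Product: 4 4-methoxy-3,5-bis(methoxymethoxy)phenol, via arylboronate 3 (not isolated)
Conditions: [Ir(OMe)(cod)]2 (cat.), 4,4'-di-tert-butyl-2,2'-bipyridine (cat.), B2pin2, THF, 80 °C; then H2O2 (30 % aq), NaOH, 0 °C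
Reagents that add atoms: bis(pinacolato)diboron, CC1(C)OB(OC1(C)C)B1OC(C)(C)C(C)(C)O1 (boron unit of 3); hydrogen peroxide, OO (oxygen of 4)
Why: Iridium-catalysed aromatic C–H borylation is governed by sterics, and in the 1,2,3-trisubstituted ring of 2 only the C–H meta to both OMOM groups has no ortho neighbour, so boron should enter there alone. Basic peroxide then converts C–B into C–O by the usual 1,2-shift from boron to oxygen in the same flask.

Step 3
Reactants: 4 4-methoxy-3,5-bis(methoxymethoxy)phenol
Product: 5 2,5-dimethoxy-1,3-bis(methoxymethoxy)benzene
Conditions: MeI, K2CO3, acetone, reflux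
Reagents that add atoms: iodomethane, CI
Why: Williamson ether synthesis on the only free phenol. It restores the mirror plane, so the two remaining ring C–H bonds are equivalent.

Step 4
Reactants: 5 2,5-dimethoxy-1,3-bis(methoxymethoxy)benzene; 6 (E)-N-methoxy-N-methylcinnamamide
Product: 9 (E)-1-[3,6-dimethoxy-2,4-bis(methoxymethoxy)phenyl]-3-phenylprop-2-en-1-one, via aryllithium 7 (not isolated), via tetrahedral lithium adduct 8 (not isolated)
Conditions: n-BuLi, THF, 0 °C; then 6, −78 to 0 °C; H2O
Reagents that add atoms: n-butyllithium, [Li]CCCC (lithium of 7 and 8 only)
Why: In this directed ortho-metalation each of the two equivalent C–H bonds lies between an OMOM and an OMe group, so a single aryllithium forms. In the Weinreb ketone synthesis the hard aryllithium adds 1,2 and the chelated adduct 8 holds until the quench, which excludes over-addition. The E alkene comes unchanged from 6.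

Step 5
Reactants: 9 (E)-1-[3,6-dimethoxy-2,4-bis(methoxymethoxy)phenyl]-3-phenylprop-2-en-1-one
Product: 10 (E)-1-(2,4-dihydroxy-3,6-dimethoxyphenyl)-3-phenylprop-2-en-1-one (2',4'-dihydroxy-3',6'-dimethoxychalcone)
Conditions: HCl (1.25 M in MeOH), 40 °C
Reagents that add atoms: none
Why: Acid-catalysed acetal exchange with methanol, as is routine for MOM-protected 2'-hydroxychalcones. The mild conditions should keep the slower oxa-Michael closure to the flavanone in the background.

Step 6
Reactants: 11 (S)-2-methylbutanoic acid
Product: 14 bis[(S)-2-methylbutanoyl] peroxide, via O-acylisourea 12 (not isolated), via peracid 13 (not isolated)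
Conditions: DCC, H2O2 (30 % aq), CH2Cl2, −15 to 0 °C; filtered, washed cold, dried, kept as a titrated CH2Cl2 solution at −20 °C, never concentrated
Reagents that add atoms: N,N'-dicyclohexylcarbodiimide, C(=NC1CCCCC1)=NC1CCCCC1 (atoms of 12 only); hydrogen peroxide, OO
Why: This is the known carbodiimide-mediated acylation of hydrogen peroxide to aliphatic diacyl peroxides: 12 is perhydrolysed to 13, which is acylated by a second molecule of 12. No base is present and the α-C–H bond is not involved, so both S centres are retained.

Step 7
Reactants: 10 2',4'-dihydroxy-3',6'-dimethoxychalcone; 14 bis[(S)-2-methylbutanoyl] peroxide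
Product: 16 2,4-dihydroxy-3,6-dimethoxy-5-[(E)-3-phenylprop-2-enoyl]phenyl (2S)-2-methylbutanoate, via C5'-acyloxy dienone 15 (not isolated)
Conditions: 14 (cold CH2Cl2 solution, slight excess, in portions), CH2Cl2/(CF3)2CHOH 4:1, 0 °C, dark, Ar
Reagents that add atoms: none
Why: Proposed new method: ring A of 10 reacts in its natural polarity as a carbon nucleophile and the carboxylate oxygen is the reversed partner: C5' attacks one peroxidic oxygen of 14 in a displacement at oxygen, the other half leaves as acid 11 (helped by hydrogen bonding from (CF3)2CHOH and from O4'–H), and the dienone 15 tautomerises at once to 16; a first attack through O4' followed by a [3,3] shift of the aryl acyl peroxide would end at the same carbon. The closest known reaction types are the ortho/para C–H acyloxylation of phenols with (PhCO2)2, the Elbs persulfate oxidation (which hydroxylates 2-hydroxyacetophenones of this kind para to the chelated OH), the C-acyloxylation of 1,3-dicarbonyl enolates with diacyl peroxides and arene C–H oxygenation with cyclic diacyl peroxides in fluorinated alcohols; what has not been shown is an α-branched aliphatic peroxide as carrier of a chiral acyloxy group with a chelated acylresorcinol as acceptor. No ring is closed and no lasting stereocentre is made, since the sp3 carbon C5' of 15 is flattened again on aromatisation. The S centre is a spectator: neither its C–H bond nor its bond to the carbonyl carbon takes part, the medium holds no base, and the step is the last one, so nothing can scramble it later. Site selectivity follows the rules of electrophilic aromatic substitution: C5' is para to O2'–H, ortho to O4'–H and to the 6'-OMe group and is the only ring carbon bearing hydrogen, whereas C1' and C3' are substituted, flanked on both sides and unable to lose a proton after attack. Over-oxidation is held back because 16 has no ring C–H left and the new acyloxy group withdraws electrons inductively and forces the 6'-OMe group out of the ring plane, so the product should be a poorer nucleophile than 10. The electron-poor enone is not epoxidised by diacyl peroxides, and O-acylation needs a phenoxide, which is absent, while O2'–H is tied up in the chelate and the acyl carbon of 14 is α-branched. The kinetic product is also the thermodynamic member of the O4'/O5' ester pair, because the free 4'-OH is para to the ketone (a vinylogous acid and hence the better leaving group of the two phenols), so the 1,2-acyl shift has no driving force.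

## Compound list

1 | 2-methoxyresorcinol (2-methoxybenzene-1,3-diol) | COc1c(O)cccc1O | starting material
2 | 2-methoxy-1,3-bis(methoxymethoxy)benzene | COCOc1cccc(OCOC)c1OC | intermediate
3 | 2-[4-methoxy-3,5-bis(methoxymethoxy)phenyl]-4,4,5,5-tetramethyl-1,3,2-dioxaborolane (formed in the flask) | COCOc1cc(B2OC(C)(C)C(C)(C)O2)cc(OCOC)c1OC | intermediate
4 | 4-methoxy-3,5-bis(methoxymethoxy)phenol | COCOc1cc(O)cc(OCOC)c1OC | intermediate
5 | 2,5-dimethoxy-1,3-bis(methoxymethoxy)benzene | COCOc1cc(OC)cc(OCOC)c1OC | intermediate
6 | (E)-N-methoxy-N-methylcinnamamide | CON(C)C(=O)/C=C/c1ccccc1 | starting material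
7 | [3,6-dimethoxy-2,4-bis(methoxymethoxy)phenyl]lithium (formed in the flask) | [Li]c1c(OC)cc(OCOC)c(OC)c1OCOC | intermediate
8 | lithium (E)-1-[3,6-dimethoxy-2,4-bis(methoxymethoxy)phenyl]-1-[methoxy(methyl)amino]-3-phenylprop-2-en-1-olate, racemic at the carbinol carbon (formed in the flask) | [Li]OC(/C=C/c1ccccc1)(N(C)OC)c1c(OC)cc(OCOC)c(OC)c1OCOC | intermediate
9 | (E)-1-[3,6-dimethoxy-2,4-bis(methoxymethoxy)phenyl]-3-phenylprop-2-en-1-one | O=C(/C=C/c1ccccc1)c1c(OC)cc(OCOC)c(OC)c1OCOC | intermediate
10 | (E)-1-(2,4-dihydroxy-3,6-dimethoxyphenyl)-3-phenylprop-2-en-1-one | O=C(/C=C/c1ccccc1)c1c(OC)cc(O)c(OC)c1O | intermediate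
11 | (S)-2-methylbutanoic acid | CC[C@H](C)C(=O)O | starting material
12 | N,N'-dicyclohexyl-O-[(S)-2-methylbutanoyl]isourea (formed in the flask) | CC[C@H](C)C(=O)OC(=NC1CCCCC1)NC1CCCCC1 | intermediate
13 | (S)-2-methylbutaneperoxoic acid (formed in the flask) | CC[C@H](C)C(=O)OO | intermediate
14 | bis[(S)-2-methylbutanoyl] peroxide | CC[C@H](C)C(=O)OOC(=O)[C@@H](C)CC | intermediate
15 | 3-cinnamoyl-6-hydroxy-2,5-dimethoxy-4-oxocyclohexa-2,5-dien-1-yl (S)-2-methylbutanoate, ring carbinol carbon undefined (formed in the flask) | CC[C@H](C)C(=O)OC1C(O)=C(OC)C(=O)C(C(=O)/C=C/c2ccccc2)=C1OC | intermediate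
16 | 2,4-dihydroxy-3,6-dimethoxy-5-[(E)-3-phenylprop-2-enoyl]phenyl (2S)-2-methylbutanoate | CC[C@H](C)C(=O)Oc1c(O)c(OC)c(O)c(C(=O)/C=C/c2ccccc2)c1OC | target

## Step count and risks

Total steps: 7. Longest linear sequence: 6 (steps 1 to 5 and 7). Step 6 is a one-step branch.

**Step 7 (key step, proposed new method).**
- What may go wrong:
  - Oxygen transfer to the ketone-deactivated ring may be slower than the unimolecular decay of the α-branched peroxide (homolysis and carboxy inversion, both faster in the polar medium).
  - Electron transfer may occur in place of displacement, followed by rapid loss of CO2 from the acyloxyl radical.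
  - Ipso attack may occur at the methoxy-bearing C3'.
- Fallback (known chemistry, C–O bond first and acyl group second), from 10:
  - Teuber oxidation with (KSO3)2NO (KH2PO4 buffer, acetone/water) should give 2-cinnamoyl-5-hydroxy-3,6-dimethoxy-1,4-benzoquinone F1.
  - Reduction with Na2S2O4 under argon gives 2',4',5'-trihydroxy-3',6'-dimethoxychalcone F2.
  - One equivalent of 11 is then attached with EDC·HCl and catalytic DMAP in CH2Cl2 at 0 °C.
  - O2'–H is held in the chelate, and the O4' and O5' monoesters interconvert by the 1,2-acyl shift, which should settle on O5'. The route is rejoined at 16.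

**Step 6.**
- What may go wrong: the peroxide may be lost during preparation and storage through carboxy inversion or homolysis, and the second acylation may be incomplete, leaving peracid that would later oxidise ring A unselectively.
- Fallback, from 10:
  - The stable commercial (PhCO2)2 in CHCl3 transfers a benzoyloxy group by the known phenol reaction to give 2,4-dihydroxy-3,6-dimethoxy-5-[(E)-3-phenylprop-2-enoyl]phenyl benzoate F3.
  - K2CO3 in MeOH under argon releases the triol F2.
  - F2 is esterified with 11 as described above, and the route is rejoined at 16.

**Step 4.**
- What may go wrong: metalation may be incomplete, 1,2-addition of the crowded di-ortho-substituted aryllithium may be sluggish, and conjugate addition to the cinnamamide may compete.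
- Fallback (electrophilic substitution instead of metalation), from 5:
  - Methanolic HCl removes both MOM groups to give 2,5-dimethoxybenzene-1,3-diol F4.
  - Friedel–Crafts acylation of F4 with cinnamoyl chloride in BF3·OEt2 can give only one regioisomer, because its two C–H positions are equivalent. The route is rejoined at 10.

**Step 5.**
- What may go wrong: acid-catalysed oxa-Michael closure of the freed O2'–H onto the enone during acetal cleavage, favoured by the 6'-OMe group, which twists the carbonyl group out of the ring plane.
- Fallback (acid step placed before the enone exists), from 5: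
  - Aryllithium 7 is quenched with N-methoxy-N-methylacetamide to give 1-[3,6-dimethoxy-2,4-bis(methoxymethoxy)phenyl]ethanone F5.
  - Methanolic HCl gives 1-(2,4-dihydroxy-3,6-dimethoxyphenyl)ethanone F6.
  - Claisen–Schmidt condensation with benzaldehyde (KOH, EtOH) builds the enone last, and the route is rejoined at 10.

## Further compounds

F1 | step 7 | 2-cinnamoyl-5-hydroxy-3,6-dimethoxy-1,4-benzoquinone | O=C(/C=C/c1ccccc1)C1=C(OC)C(=O)C(O)=C(OC)C1=O
F2 | step 7 | (E)-1-(2,4,5-trihydroxy-3,6-dimethoxyphenyl)-3-phenylprop-2-en-1-one | O=C(/C=C/c1ccccc1)c1c(OC)c(O)c(O)c(OC)c1O
F3 | step 6 | 2,4-dihydroxy-3,6-dimethoxy-5-[(E)-3-phenylprop-2-enoyl]phenyl benzoate | O=C(Oc1c(O)c(OC)c(O)c(C(=O)/C=C/c2ccccc2)c1OC)c1ccccc1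
F4 | step 4 | 2,5-dimethoxybenzene-1,3-diol | COc1cc(O)c(OC)c(O)c1
F5 | step 5 | 1-[3,6-dimethoxy-2,4-bis(methoxymethoxy)phenyl]ethanone | CC(=O)c1c(OC)cc(OCOC)c(OC)c1OCOC
F6 | step 5 | 1-(2,4-dihydroxy-3,6-dimethoxyphenyl)ethanone | CC(=O)c1c(OC)cc(O)c(OC)c1O
A1 | alternative 1 | 1-(2,4,5-trihydroxy-3,6-dimethoxyphenyl)ethanone | CC(=O)c1c(OC)c(O)c(O)c(OC)c1O
A2 | alternative 1 | (E)-1-[2,5-dihydroxy-3,6-dimethoxy-4-(methoxymethoxy)phenyl]-3-phenylprop-2-en-1-one | O=C(/C=C/c1ccccc1)c1c(OC)c(O)c(OCOC)c(OC)c1O
A3 | alternative 2 | (S)-1-{2,4-dihydroxy-3,6-dimethoxy-5-[(E)-3-phenylprop-2-enoyl]phenyl}-2-methylbutan-1-one | CC[C@H](C)C(=O)c1c(O)c(OC)c(O)c(C(=O)/C=C/c2ccccc2)c1OC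
A4 | alternative 3 | 3-cinnamoyl-2-methoxy-1-[(Z)-2-methoxy-1-(methoxymethoxy)vinyl]-4-oxocyclobut-2-en-1-yl (S)-2-methylbutanoate, both epimers at the ring carbinol carbon | CC[C@H](C)C(=O)OC1(/C(OCOC)=C/OC)C(OC)=C(C(=O)/C=C/c2ccccc2)C1=O
A5 | alternative 3 | 4-hydroxy-3,6-dimethoxy-2-(methoxymethoxy)-5-[(E)-3-phenylprop-2-enoyl]phenyl (S)-2-methylbutanoate | CC[C@H](C)C(=O)Oc1c(OCOC)c(OC)c(O)c(C(=O)/C=C/c2ccccc2)c1OC
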